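**Strategy.** Everything rests on making the lower D ring (C4a to C8a, pentasubstituted, C6–H) on upper C4 instead of joining two flavans. D-ring C8 carries upper C4, while C8a–O1 and C4a–C4 belong to the lower pyran, so the 4β→8 connectivity can be fixed by how the arene is assembled. In one thermal operation a C4-(siloxyethynyl) hexa-O-benzylepigallocatechin and a 3-benzyloxy-4-[(trans-arylepoxy)methyl]cyclobutenone should combine by vinylketene [2+2], 4π opening and 6π closure (C8–C8a, C6–C7, C4a–C8a). The new C8a phenol then opens the epoxide at its benzylic carbon (O1–C2) and closes the catechin pyran 2,3-trans.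

Key step: step 12

Remark: ring carbon C4 of cyclobutenones 24 and 25 and the transient sp3 carbons of 27 and 29 are left undefined (epimer mixtures) because all become sp2 in step 12; the benzyloxy group is brought in with the ynol ether, since an alkoxy exchange on the vinylogous ester could move the ring double bond to the side-chain carbon.

Step 1
Reactants: 1 (−)-epigallocatechin
Product: 2 5,7,3',4',5'-penta-O-benzyl-(−)-epigallocatechin
Conditions: BnBr (5.5 equiv), K2CO3, DMF (degassed), −10 °C → rt, Ar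
Reagents that add atoms: benzyl bromide, BrCc1ccccc1
Why: Williamson etherification with carbonate base should benzylate the five phenols and leave the less acidic secondary 3-OH and the C2/C3 configuration untouched; air is excluded because the pyrogallol ring oxidises easily in base.

Step 2
Reactants: 2 5,7,3',4',5'-penta-O-benzyl-(−)-epigallocatechin
Product: 3 3,5,7,3',4',5'-hexa-O-benzyl-(−)-epigallocatechin
Conditions: NaH, BnBr, Bu4NI (cat.), DMF, 0 °C → rt
Reagents that add atoms: benzyl bromide, BrCc1ccccc1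
Why: Williamson O-alkylation of the secondary alkoxide; with every phenol capped there is no quinone-methide pathway for C2 epimerisation.

Step 3
Reactants: 3 3,5,7,3',4',5'-hexa-O-benzyl-(−)-epigallocatechin
Product: 4 4β-(2-ethoxyethoxy)-3,5,7,3',4',5'-hexa-O-benzyl-(−)-epigallocatechin
Conditions: DDQ (2 equiv), 2-ethoxyethanol (5 equiv), CH2Cl2, rt; DMAP quench
Reagents that add atoms: 2-ethoxyethanol, CCOCCO
Why: DDQ benzylic oxidation (hydride abstraction at C4, activated by the 5,7-dialkoxy A ring) and capture of the cation by the alcohol anti to the C3 benzyloxy group should give the 3,4-trans ether; this C4 centre is ionised again in step 4.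

Step 4
Reactants: 4 4β-(2-ethoxyethoxy)-3,5,7,3',4',5'-hexa-O-benzyl-(−)-epigallocatechin; 5 potassium (trimethylsilyl)ethynyltrifluoroborate
Product: 6 4β-[(trimethylsilyl)ethynyl]-3,5,7,3',4',5'-hexa-O-benzyl-(−)-epigallocatechin
Conditions: 5 (3 equiv), BF3·OEt2 (2.5 equiv), CH2Cl2/MeCN, −40 → 0 °C
Reagents that add atoms: none
Why: Lewis-acid ionisation of the C4 ether to the A-ring-stabilised benzylic cation and its capture by the alkynyl borate (alkynyltrifluoroborate alkynylation of a stabilised carbocation) should occur on the β face, anti to both the C3 benzyloxy and the C2 aryl group of the 2,3-cis series, which sets C4 as 3,4-trans.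

Step 5
Reactants: 6 4β-[(trimethylsilyl)ethynyl]-3,5,7,3',4',5'-hexa-O-benzyl-(−)-epigallocatechin
Product: 7 4β-ethynyl-3,5,7,3',4',5'-hexa-O-benzyl-(−)-epigallocatechin
Conditions: K2CO3 (cat.), MeOH/THF, rt
Reagents that add atoms: none
Why: base-mediated protodesilylation of an alkynylsilane; C4–H is far too weakly acidic to epimerise under carbonate.

Step 6
Reactants: 7 4β-ethynyl-3,5,7,3',4',5'-hexa-O-benzyl-(−)-epigallocatechin
Product: 10 4β-[(triisopropylsilyloxy)ethynyl]-3,5,7,3',4',5'-hexa-O-benzyl-(−)-epigallocatechin, via lithium acetylide 8 (not isolated), via lithium ynolate 9 (not isolated)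
Conditions: LiHMDS (2.1 equiv), THF, −78 °C; t-BuOOH (1.0 equiv, anhydrous in PhMe), −78 → 0 °C; TIPSOTf (1.2 equiv), −78 °C → rt
Reagents that add atoms: tert-butyl hydroperoxide, CC(C)(C)OO; triisopropylsilyl trifluoromethanesulfonate, CC(C)[Si](C(C)C)(C(C)C)OS(=O)(=O)C(F)(F)F
Why: oxidation of a lithium acetylide by lithium tert-butyl peroxide (electrophilic oxygen transfer) gives the ynolate, which the bulky silyl triflate should trap on oxygen to the siloxyalkyne; C4 is not involved.

Step 7
Reactants: 11 3,4-bis(benzyloxy)benzaldehyde; 12 (3-carboxypropyl)triphenylphosphonium bromide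
Product: 14 (E)-5-[3,4-bis(benzyloxy)phenyl]pent-4-enoic acid, via carboxylate ylide 13 (not isolated)
Conditions: NaHMDS (2.2 equiv), THF, 0 °C → rt; aq. HCl work-up; recrystallisation
Reagents that add atoms: none
Why: Wittig olefination; carboxylate-bearing ylides are known to favour the E alkene with aromatic aldehydes, and recrystallisation of the acid should remove residual Z isomer (E geometry is required for the trans epoxide).

Step 8
Reactants: 15 benzyl alcohol; 16 trichloroethylene
Product: 18 benzyl (E)-1,2-dichlorovinyl ether, via dichloroacetylene 17 (not isolated)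
Conditions: KH (1.2 equiv), THF, 0 °C; then 16, −50 °C → rt
Reagents that add atoms: none
Why: base-induced elimination of trichloroethylene to dichloroacetylene and anti addition of the alkoxide (the dichlorovinyl ether entry to ynol ethers) should give the E ether; the hazardous dichloroacetylene stays in solution.

Step 9
Reactants: 18 benzyl (E)-1,2-dichlorovinyl ether
Product: 21 benzyloxyacetylene (benzyl ethynyl ether), via benzyl chloroethynyl ether 19 (not isolated), via lithium benzyloxyacetylide 20 (not isolated)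
Conditions: n-BuLi (2.2 equiv), Et2O, −78 °C; MeOH (1.1 equiv), −78 °C; cold aqueous wash, dried Et2O solution kept ≤ 0 °C and used at once
Reagents that add atoms: none
Why: dehydrochlorination to the chloroalkyne and lithium–chlorine exchange give the lithium alkoxyacetylide, which is protonated cold to the terminal ynol ether; it is kept cold in solution because benzyl alkynyl ethers rearrange sigmatropically on warming.

Step 10
Reactants: 14 (E)-5-[3,4-bis(benzyloxy)phenyl]pent-4-enoic acid; 21 benzyloxyacetylene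
Product: 24 3-(benzyloxy)-4-[(E)-3-[3,4-bis(benzyloxy)phenyl]prop-2-en-1-yl]cyclobut-2-en-1-one, via acid chloride 22 (not isolated), via alkylketene 23 (not isolated)
Conditions: (COCl)2, DMF (cat.), CH2Cl2, 0 °C → rt, evaporate; then slow addition to 21 (2.5 equiv), Et3N (1.3 equiv), Et2O, 0 °C → rt
Reagents that add atoms: none
Why: dehydrochlorination of the acid chloride gives the monoalkylketene, and its [2+2] cycloaddition with the ynol ether joins the ketene carbonyl carbon to the unsubstituted alkyne carbon, so benzyloxy lands on C3 and the side chain on C4 with no later exchange; slow addition limits ketene dimerisation and the one-carbon tether excludes an intramolecular ketene–alkene reaction.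

Step 11
Reactants: 24 3-(benzyloxy)-4-[(E)-3-[3,4-bis(benzyloxy)phenyl]prop-2-en-1-yl]cyclobut-2-en-1-one
Product: 25 3-(benzyloxy)-4-{[(2S,3S)-3-[3,4-bis(benzyloxy)phenyl]oxiran-2-yl]methyl}cyclobut-2-en-1-one
Conditions: ent-Shi ketone (L-fructose-derived, 30 mol%), Oxone, K2CO3, Bu4NHSO4 (cat.), MeCN/DMM/aq. borate–EDTA buffer (pH ca. 10.5), −5 → 0 °C; chromatography on Et3N-deactivated silica
Reagents that add atoms: Oxone (potassium peroxymonosulfate), [K+].[O-]S(=O)(=O)OO
Why: Shi epoxidation: the chiral dioxirane attacks the electron-rich trans-disubstituted styrene through the spiro transition state, and the L-fructose-derived ketone should give the (S,S) epoxide (the D-ketone gives R,R with trans-β-alkylstyrenes), while the electron-poor vinylogous-ester C=C is left alone.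

Step 12
Reactants: 10 4β-[(triisopropylsilyloxy)ethynyl]-3,5,7,3',4',5'-hexa-O-benzyl-(−)-epigallocatechin; 25 3-(benzyloxy)-4-{[(2S,3S)-3-[3,4-bis(benzyloxy)phenyl]oxiran-2-yl]methyl}cyclobut-2-en-1-one
Product: 31 3,5,7,3',4',5'-hexa-O-benzylepigallocatechin-(4β→8)-[5,3',4'-tri-O-benzyl-7-O-triisopropylsilyl-(+)-catechin], via vinylketene 26 (not isolated), via vinylcyclobutenone 27 (not isolated), via dienylketene 28 (not isolated), via cyclohexadienone 29 (not isolated), via epoxy phenol 30 (not isolated)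
Conditions: 10 (1.1 equiv), PhMe (degassed, base-washed glass), 80 → 110 °C; then rt, PPTS (10 mol%)
Reagents that add atoms: none
Why: Proposed new method: heating opens cyclobutenone 25 by 4π electrocyclic cleavage (side chain rotating outward) to vinylketene 26, whose ketene carbon is attacked by the flavanyl-bearing β-carbon of ynol ether 10 in a regiospecific [2+2] (C8–C8a, C6–C7), and adduct 27 opens again (4π) to dienylketene 28, which closes by 6π electrocyclisation (C4a–C8a) and tautomerises via 29 to phenol 30. The closest known reaction type is the Danheiser benzannulation of cyclobutenones with siloxyalkynes to resorcinol monosilyl ethers; new here are the 3-alkoxy-4-alkylcyclobutenone, the secondary flavan-4-yl group on the alkyne and the coupling to an epoxide opening. The D ring is closed by 6π electrocyclisation of the dienylketene and the lower pyran by 6-endo-tet attack of the C8a phenol on the benzylic epoxide carbon (O1–C2), a closure known from phenol/aryl-epoxide routes to 2,3-trans flavan-3-ols and finished here with catalytic PPTS once no ketene is left. The one new stereocentre, lower C2, results from inversion at the benzylic carbon, so the (S,S) epoxide from step 11 should give (2R,3S) with C3 carried over unchanged, while upper C2, C3 and C4 are spectators. Two selectivities are needed: the 4→8 pattern, secured by the polarisation of the ynol ether (flavanyl group ortho to the new hydroxyl, side chain on the other ortho carbon, silyloxy at C7), and 6-endo over 5-exo opening, secured by the electron-rich 3,4-bis(benzyloxy)phenyl group, which stabilises positive charge at the benzylic carbon under neutral to weakly acidic conditions. A slight excess of 10 keeps the vinylketene concentration low so that neither the hindered phenol nor the liberated secondary alcohol is acylated.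

Step 13
Reactants: 31 3,5,7,3',4',5'-hexa-O-benzylepigallocatechin-(4β→8)-[5,3',4'-tri-O-benzyl-7-O-triisopropylsilyl-(+)-catechin]
Product: 32 3,5,7,3',4',5'-hexa-O-benzylepigallocatechin-(4β→8)-[5,3',4'-tri-O-benzyl-(+)-catechin]
Conditions: TBAF, AcOH (1:1), THF, 0 °C
Reagents that add atoms: none
Why: fluoride cleavage of the aryl silyl ether (Si–F bond formation), buffered with acetic acid so that no free phenoxide is left to oxidise.

Step 14
Reactants: 32 3,5,7,3',4',5'-hexa-O-benzylepigallocatechin-(4β→8)-[5,3',4'-tri-O-benzyl-(+)-catechin]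
Product: 33 epigallocatechin-(4β→8)-catechin (CNP0225927.1)
Conditions: H2 (1 atm), Pd(OH)2/C, THF/MeOH/H2O, rt; filtration, Sephadex LH-20, lyophilisation
Reagents that add atoms: none
Why: catalytic hydrogenolysis of the nine benzyl ethers under neutral conditions should leave the acid-labile interflavan C4–C8 bond and all five stereocentres untouched.

**Compound list**

1 | (−)-epigallocatechin, (2R,3R) | O[C@@H]1Cc2c(O)cc(O)cc2O[C@@H]1c1cc(O)c(O)c(O)c1 | starting material
2 | 5,7,3',4',5'-penta-O-benzyl-(−)-epigallocatechin, (2R,3R) | c1ccccc1COc1cc(OCc3ccccc3)c2c(c1)O[C@H](c1cc(OCc3ccccc3)c(OCc3ccccc3)c(OCc3ccccc3)c1)[C@H](O)C2 | intermediate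
3 | 3,5,7,3',4',5'-hexa-O-benzyl-(−)-epigallocatechin, (2R,3R) | c1ccccc1COc1cc(OCc3ccccc3)c2c(c1)O[C@H](c1cc(OCc3ccccc3)c(OCc3ccccc3)c(OCc3ccccc3)c1)[C@H](OCc3ccccc3)C2 | intermediate
4 | 4β-(2-ethoxyethoxy)-hexa-O-benzyl-(−)-epigallocatechin (2,3-cis, 3,4-trans) | c1ccccc1COc1cc(OCc3ccccc3)c2c(c1)O[C@H](c1cc(OCc3ccccc3)c(OCc3ccccc3)c(OCc3ccccc3)c1)[C@H](OCc3ccccc3)[C@H]2OCCOCC | intermediate
5 | potassium (trimethylsilyl)ethynyltrifluoroborate | C[Si](C)(C)C#C[B-](F)(F)F.[K+] | starting material
6 | 4β-[(trimethylsilyl)ethynyl]-hexa-O-benzyl-(−)-epigallocatechin (2,3-cis, 3,4-trans) | c1ccccc1COc1cc(OCc3ccccc3)c2c(c1)O[C@H](c1cc(OCc3ccccc3)c(OCc3ccccc3)c(OCc3ccccc3)c1)[C@H](OCc3ccccc3)[C@H]2C#C[Si](C)(C)C | intermediate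
7 | 4β-ethynyl-hexa-O-benzyl-(−)-epigallocatechin | c1ccccc1COc1cc(OCc3ccccc3)c2c(c1)O[C@H](c1cc(OCc3ccccc3)c(OCc3ccccc3)c(OCc3ccccc3)c1)[C@H](OCc3ccccc3)[C@H]2C#C | intermediate
8 | lithium acetylide of 7 (not isolated) | c1ccccc1COc1cc(OCc3ccccc3)c2c(c1)O[C@H](c1cc(OCc3ccccc3)c(OCc3ccccc3)c(OCc3ccccc3)c1)[C@H](OCc3ccccc3)[C@H]2C#[C-].[Li+] | intermediate
9 | lithium ynolate, flavan-4β-yl-C≡C–OLi (not isolated) | c1ccccc1COc1cc(OCc3ccccc3)c2c(c1)O[C@H](c1cc(OCc3ccccc3)c(OCc3ccccc3)c(OCc3ccccc3)c1)[C@H](OCc3ccccc3)[C@H]2C#C[O-].[Li+] | intermediate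
10 | 4β-[(triisopropylsilyloxy)ethynyl]-hexa-O-benzyl-(−)-epigallocatechin (key-step precursor) | c1ccccc1COc1cc(OCc3ccccc3)c2c(c1)O[C@H](c1cc(OCc3ccccc3)c(OCc3ccccc3)c(OCc3ccccc3)c1)[C@H](OCc3ccccc3)[C@H]2C#CO[Si](C(C)C)(C(C)C)C(C)C | intermediate
11 | 3,4-bis(benzyloxy)benzaldehyde | O=Cc1ccc(OCc2ccccc2)c(OCc2ccccc2)c1 | starting material
12 | (3-carboxypropyl)triphenylphosphonium bromide | [Br-].OC(=O)CCC[P+](c1ccccc1)(c1ccccc1)c1ccccc1 | starting material
13 | sodium 4-(triphenylphosphoranylidene)butanoate, carboxylate ylide (not isolated) | [Na+].[O-]C(=O)CCC=P(c1ccccc1)(c1ccccc1)c1ccccc1 | intermediate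
14 | (E)-5-[3,4-bis(benzyloxy)phenyl]pent-4-enoic acid | OC(=O)CC/C=C/c1ccc(OCc2ccccc2)c(OCc2ccccc2)c1 | intermediate
15 | benzyl alcohol | OCc1ccccc1 | starting material
16 | trichloroethylene | ClC=C(Cl)Cl | starting material
17 | dichloroacetylene (not isolated) | ClC#CCl | intermediate
18 | benzyl (E)-1,2-dichlorovinyl ether | Cl/C=C(/Cl)OCc1ccccc1 | intermediate
19 | benzyl chloroethynyl ether (not isolated) | ClC#COCc1ccccc1 | intermediate
20 | lithium benzyloxyacetylide (not isolated) | [Li+].[C-]#COCc1ccccc1 | intermediate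
21 | benzyloxyacetylene (benzyl ethynyl ether) | C#COCc1ccccc1 | intermediate
22 | (E)-5-[3,4-bis(benzyloxy)phenyl]pent-4-enoyl chloride (not isolated) | ClC(=O)CC/C=C/c1ccc(OCc2ccccc2)c(OCc2ccccc2)c1 | intermediate
23 | (E)-5-[3,4-bis(benzyloxy)phenyl]penta-1,4-dien-1-one, alkylketene (not isolated) | O=C=CC/C=C/c1ccc(OCc2ccccc2)c(OCc2ccccc2)c1 | intermediate
24 | 3-(benzyloxy)-4-[(E)-3-[3,4-bis(benzyloxy)phenyl]prop-2-en-1-yl]cyclobut-2-en-1-one (C4 racemic) | O=C1C=C(OCc2ccccc2)C1C/C=C/c1ccc(OCc2ccccc2)c(OCc2ccccc2)c1 | intermediate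
25 | 3-(benzyloxy)-4-{[(2S,3S)-3-[3,4-bis(benzyloxy)phenyl]oxiran-2-yl]methyl}cyclobut-2-en-1-one (C4 epimers; key-step precursor) | O=C1C=C(OCc2ccccc2)C1C[C@@H]1O[C@H]1c1ccc(OCc2ccccc2)c(OCc2ccccc2)c1 | intermediate
26 | (Z)-3-(benzyloxy)-5-[(2S,3S)-3-[3,4-bis(benzyloxy)phenyl]oxiran-2-yl]penta-1,3-dien-1-one, vinylketene (not isolated) | O=C=C/C(OCc2ccccc2)=C/C[C@@H]1O[C@H]1c1ccc(OCc2ccccc2)c(OCc2ccccc2)c1 | intermediate
27 | 2-(flavan-4β-yl)-3-(triisopropylsilyloxy)-4-[1-(benzyloxy)-3-(epoxyaryl)prop-1-enyl]cyclobut-2-en-1-one, [2+2] adduct (not isolated) | c1ccccc1COc1cc(OCc3ccccc3)c2c(c1)O[C@H](c1cc(OCc3ccccc3)c(OCc3ccccc3)c(OCc3ccccc3)c1)[C@H](OCc3ccccc3)[C@H]2C4=C(O[Si](C(C)C)(C(C)C)C(C)C)C(C4=O)/C(OCc3ccccc3)=C/C[C@@H]5O[C@H]5c6ccc(OCc3ccccc3)c(OCc3ccccc3)c6 | intermediate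
28 | 2-(flavan-4β-yl)-3-(triisopropylsilyloxy)-5-(benzyloxy)-7-(epoxyaryl)hepta-1,3,5-trien-1-one, dienylketene with cis central C=C (not isolated) | c1ccccc1COc1cc(OCc3ccccc3)c2c(c1)O[C@H](c1cc(OCc3ccccc3)c(OCc3ccccc3)c(OCc3ccccc3)c1)[C@H](OCc3ccccc3)[C@H]2C(=C=O)/C(O[Si](C(C)C)(C(C)C)C(C)C)=C\C(OCc3ccccc3)=C\C[C@@H]5O[C@H]5c6ccc(OCc3ccccc3)c(OCc3ccccc3)c6 | intermediate
29 | 2-(flavan-4β-yl)-3-(triisopropylsilyloxy)-5-(benzyloxy)-6-[(epoxyaryl)methyl]cyclohexa-2,4-dien-1-one (not isolated) | c1ccccc1COc1cc(OCc3ccccc3)c2c(c1)O[C@H](c1cc(OCc3ccccc3)c(OCc3ccccc3)c(OCc3ccccc3)c1)[C@H](OCc3ccccc3)[C@H]2C4=C(O[Si](C(C)C)(C(C)C)C(C)C)C=C(OCc3ccccc3)C(C4=O)C[C@@H]5O[C@H]5c6ccc(OCc3ccccc3)c(OCc3ccccc3)c6 | intermediate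
30 | 2-(flavan-4β-yl)-3-(triisopropylsilyloxy)-5-(benzyloxy)-6-{[(2S,3S)-3-[3,4-bis(benzyloxy)phenyl]oxiran-2-yl]methyl}phenol, epoxy phenol (not isolated) | c1ccccc1COc1cc(OCc3ccccc3)c2c(c1)O[C@H](c1cc(OCc3ccccc3)c(OCc3ccccc3)c(OCc3ccccc3)c1)[C@H](OCc3ccccc3)[C@H]2c4c(O[Si](C(C)C)(C(C)C)C(C)C)cc(OCc3ccccc3)c(C[C@@H]5O[C@H]5c6ccc(OCc3ccccc3)c(OCc3ccccc3)c6)c4O | intermediate
31 | hexa-O-benzylepigallocatechin-(4β→8)-[5,3',4'-tri-O-benzyl-7-O-triisopropylsilyl-(+)-catechin], lower 3-OH free (key-step product) | c1ccccc1COc1cc(OCc3ccccc3)c2c(c1)O[C@H](c1cc(OCc3ccccc3)c(OCc3ccccc3)c(OCc3ccccc3)c1)[C@H](OCc3ccccc3)[C@H]2c1c(O[Si](C(C)C)(C(C)C)C(C)C)cc(OCc3ccccc3)c2c1O[C@H](c1ccc(OCc3ccccc3)c(OCc3ccccc3)c1)[C@@H](O)C2 | intermediate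
32 | hexa-O-benzylepigallocatechin-(4β→8)-[5,3',4'-tri-O-benzyl-(+)-catechin] | c1ccccc1COc1cc(OCc3ccccc3)c2c(c1)O[C@H](c1cc(OCc3ccccc3)c(OCc3ccccc3)c(OCc3ccccc3)c1)[C@H](OCc3ccccc3)[C@H]2c1c(O)cc(OCc3ccccc3)c2c1O[C@H](c1ccc(OCc3ccccc3)c(OCc3ccccc3)c1)[C@@H](O)C2 | intermediate
33 | epigallocatechin-(4β→8)-catechin (upper 2R,3R,4R; lower 2R,3S) | Oc1cc(O)c2c(c1)O[C@H](c1cc(O)c(O)c(O)c1)[C@H](O)[C@H]2c1c(O)cc(O)c2c1O[C@H](c1ccc(O)c(O)c1)[C@@H](O)C2 | target

**Totals.** Total step count: 14. Longest linear sequence: 9 steps (steps 1–6, then 12–14, from (−)-epigallocatechin).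

**Steps most likely to fail**

Step 12. The [2+2] at the hindered alkyne carbon may be too slow, so the vinylketene dimerises or acylates hydroxyl groups. The epoxide may also ionise before the phenol arrives, with loss of the inversion at lower C2 or competing 5-exo opening. The fallback uses known chemistry and sets out from 4. Compound 4 is ionised with TMSOTf in CH2Cl2 at −78 °C in the presence of an excess of 5,7,3',4'-tetra-O-benzyl-(+)-catechin F1, itself made from commercial (+)-catechin with BnBr and K2CO3 in DMF. This Lewis-acid Friedel–Crafts condensation of a flavan-4-yl cation with a flavan A ring is the established way to 4→8 procyanidins, with attack anti to the C3 substituent and mainly at C8. It should give hexa-O-benzylepigallocatechin-(4β→8)-(5,7,3',4'-tetra-O-benzylcatechin) F2, which is hydrogenolysed under the conditions of step 14; the route is rejoined at 33.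

Step 11. The strained vinylogous ester may be hydrolysed or undergo Baeyer–Villiger oxidation in basic aqueous Oxone, or the facial selectivity may be poor. The fallback sets out from 24, which is epoxidised with dimethyldioxirane in acetone at 0 °C (neutral, anhydrous). This gives the racemic trans epoxide, that is 25 together with 3-(benzyloxy)-4-{[(2R,3R)-3-[3,4-bis(benzyloxy)phenyl]oxiran-2-yl]methyl}cyclobut-2-en-1-one F3. The mixture is taken through step 12 with enantiopure 10, so that the upper unit resolves the lower one. Compound 31 is then separated by chromatography from its diastereomer hexa-O-benzylepigallocatechin-(4β→8)-[5,3',4'-tri-O-benzyl-7-O-triisopropylsilyl-ent-catechin] F4, and the route is rejoined at 31.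

Step 10. The benzyl ynol ether may rearrange before it meets the ketene, or the monoalkylketene may dimerise. The fallback sets out from 14. The same acid chloride and triethylamine protocol is run with commercial, thermally robust ethoxyacetylene to give 3-ethoxy-4-[(E)-3-[3,4-bis(benzyloxy)phenyl]prop-2-en-1-yl]cyclobut-2-en-1-one F5. Acid-catalysed transetherification of this vinylogous ester with benzyl alcohol (PPTS, benzene, removal of ethanol, stopped before the ring double bond can migrate) then leads back to the route at 24.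

**Further compounds**

F1 | step 12 | 5,7,3',4'-tetra-O-benzyl-(+)-catechin | c1ccccc1COc1cc(OCc3ccccc3)c2c(c1)O[C@H](c1ccc(OCc3ccccc3)c(OCc3ccccc3)c1)[C@@H](O)C2
F2 | step 12 | hexa-O-benzylepigallocatechin-(4β→8)-(5,7,3',4'-tetra-O-benzylcatechin) | c1ccccc1COc1cc(OCc3ccccc3)c2c(c1)O[C@H](c1cc(OCc3ccccc3)c(OCc3ccccc3)c(OCc3ccccc3)c1)[C@H](OCc3ccccc3)[C@H]2c1c(OCc3ccccc3)cc(OCc3ccccc3)c2c1O[C@H](c1ccc(OCc3ccccc3)c(OCc3ccccc3)c1)[C@@H](O)C2
F3 | step 11 | 3-(benzyloxy)-4-{[(2R,3R)-3-[3,4-bis(benzyloxy)phenyl]oxiran-2-yl]methyl}cyclobut-2-en-1-one | O=C1C=C(OCc2ccccc2)C1C[C@H]1O[C@@H]1c1ccc(OCc2ccccc2)c(OCc2ccccc2)c1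
F4 | step 11 | hexa-O-benzylepigallocatechin-(4β→8)-[5,3',4'-tri-O-benzyl-7-O-triisopropylsilyl-ent-catechin] (lower 2S,3R) | c1ccccc1COc1cc(OCc3ccccc3)c2c(c1)O[C@H](c1cc(OCc3ccccc3)c(OCc3ccccc3)c(OCc3ccccc3)c1)[C@H](OCc3ccccc3)[C@H]2c1c(O[Si](C(C)C)(C(C)C)C(C)C)cc(OCc3ccccc3)c2c1O[C@@H](c1ccc(OCc3ccccc3)c(OCc3ccccc3)c1)[C@H](O)C2
F5 | step 10 | 3-ethoxy-4-[(E)-3-[3,4-bis(benzyloxy)phenyl]prop-2-en-1-yl]cyclobut-2-en-1-one | O=C1C=C(OCC)C1C/C=C/c1ccc(OCc2ccccc2)c(OCc2ccccc2)c1
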